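**Plan**
- Cuts, in retrosynthetic order: the five MOM acetals; the enone Cα=Cβ bond (Claisen–Schmidt) and the acetyl–ring A bond (ortho-lithiation); the oxane O1–C6 bond (benzylic cation closure) and the C6–aryl bond (aryl Grignard on a lactol); the C4–ring A bond; in the chain, the enal C=C (cross-metathesis) and the allyl C–C bond (allylation).
- Enabling feature: C4 of the oxane (O1, C2 with the arylethyl arm, C4, C6 with the aryl) is a benzylic CH bonded to the one ring A carbon that lies between two oxygens, with the C3 and C5 methylenes on either side. This is the pattern left when a ring carbon of C3-symmetric phloroglucinol adds to the β-carbon of an enal and a neighbouring OH stores the C5–C6 arm as a lactol.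
- Forward order: arylpropanal → allylation → cross-metathesis (C7 enal) → organocatalytic arylation with chroman-2-ol closure (temporary ring) → Grignard opening → phenol differentiation → oxane ring → acetyl → chalcone → deprotection.
- Stereochemistry: C2 (S) from a Keck allylation with (R)-BINOL/Ti(OiPr)4; C4 (R) from the (S)-diphenylprolinol silyl ether catalyst; C6 (S) by thermodynamic control in the reversible cationic closure (all-equatorial 2,4,6-cis chair); the enone is E by dehydration.
- Protecting groups: MOM on every phenol that ends free, so the last step is dilute acid and no hydrogenation meets the enone; the para oxygen of ring A is singled out by a bulky silyl relay.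

Key step: step 6

Remark: the carbon that becomes C6 is carried as an epimer mixture (9, 12–16) because step 12 re-sets it. The descriptor at the ring-A-bearing carbon switches between R and S in 12–14 only because the silyl ether changes the CIP ranking of its two CH2 arms; the spatial arrangement set in step 6 is unchanged.

**Route**

Step 1
Reactants: 1 methyl 3-(4-hydroxyphenyl)propanoate
Product: 2 methyl 3-[4-(methoxymethoxy)phenyl]propanoate
Conditions: MOMCl, i-Pr2NEt, CH2Cl2, 0 °C → rt
Reagents that add atoms: chloromethyl methyl ether, COCCl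
Why: O-alkylation of the phenol by the reactive α-chloro ether (acetal formation) under amine base should proceed cleanly and leaves the ester untouched.

Step 2
Reactants: 2 methyl 3-[4-(methoxymethoxy)phenyl]propanoate
Product: 3 3-[4-(methoxymethoxy)phenyl]propanal
Conditions: i-Bu2AlH (1.1 equiv), CH2Cl2, −78 °C; aq potassium sodium tartrate
Reagents that add atoms: none
Why: Partial reduction of a methyl ester with i-Bu2AlH at −78 °C should stop at the aldehyde because the aluminium hemiacetal persists until work-up.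

Step 3
Reactants: 3 3-[4-(methoxymethoxy)phenyl]propanal
Product: 4 (3S)-1-[4-(methoxymethoxy)phenyl]hex-5-en-3-ol
Conditions: (R)-BINOL (10 mol%), Ti(OiPr)4 (10 mol%), 4 Å MS, Bu3SnCH2CH=CH2, CH2Cl2, −20 °C
Reagents that add atoms: allyltributylstannane, C=CC[Sn](CCCC)(CCCC)CCCC
Why: In the Keck asymmetric allylation the (R)-BINOL–titanium Lewis acid directs allyl transfer from tin to the Re face of the aldehyde, which for this unbranched aldehyde should give the (S)-homoallylic alcohol (the later C2).

Step 4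
Reactants: 4 (3S)-1-[4-(methoxymethoxy)phenyl]hex-5-en-3-ol
Product: 5 tert-butyl{[(3S)-1-[4-(methoxymethoxy)phenyl]hex-5-en-3-yl]oxy}dimethylsilane
Conditions: TBSCl, imidazole, DMF, rt
Reagents that add atoms: tert-butyldimethylsilyl chloride, CC(C)(C)[Si](C)(C)Cl
Why: Imidazole-promoted silylation of an unhindered secondary alcohol is routine and masks the oxygen that would otherwise add to the enal.

Step 5
Reactants: 5 tert-butyl{[(3S)-1-[4-(methoxymethoxy)phenyl]hex-5-en-3-yl]oxy}dimethylsilane
Product: 6 (2E,5S)-5-(tert-butyldimethylsilyloxy)-7-[4-(methoxymethoxy)phenyl]hept-2-enal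
Conditions: crotonaldehyde (5 equiv), second-generation Hoveyda–Grubbs catalyst RuCl2(H2IMes)(=CH-C6H4-2-OiPr) (5 mol%), CH2Cl2, 40 °C
Reagents that add atoms: crotonaldehyde, C/C=C/C=O
Why: Olefin cross-metathesis of a terminal alkene with excess crotonaldehyde should give the E-enal, driven by loss of propene.

Step 6
Reactants: 6 (2E,5S)-5-(tert-butyldimethylsilyloxy)-7-[4-(methoxymethoxy)phenyl]hept-2-enal; 7 phloroglucinol
Product: 9 (4R)-4-{(2S)-2-(tert-butyldimethylsilyloxy)-4-[4-(methoxymethoxy)phenyl]butyl}chromane-2,5,7-triol (both anomers), via open-chain aldehyde 8 (not isolated)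
Conditions: 7 (3 equiv), (S)-α,α-diphenylprolinol trimethylsilyl ether (20 mol%), PhCO2H (20 mol%), THF/toluene, 0 °C → rt
Reagents that add atoms: none
Why: The secondary amine condenses with enal 6 to an (E)-configured, s-trans iminium ion whose diphenyl(silyloxy)methyl group blocks one face, and a ring carbon of phloroglucinol adds to C3 (the β-carbon) from the open Re face in a Friedel–Crafts-type Michael addition that forms the C4–ring A bond. Hydrolysis of the resulting enamine frees aldehyde 8 and returns the catalyst, and a flanking phenol adds to the formyl group in a 6-exo-trig closure to the chroman-2-ol, a temporary ring. The closest known reaction type is the diarylprolinol silyl ether-catalysed Friedel–Crafts alkylation/hemiacetalisation of naphthols, sesamol and 3,5-dialkoxyphenols with enals. The new centre (4R in 9, the later C4) is under catalyst control, the silyloxy centre lying 1,3 to it as a spectator, while the anomeric centre is left as a mixture because step 7 destroys it. The step needs C- over O-alkylation and mono- over bis-alkylation: the symmetry of phloroglucinol leaves one kind of carbon site, reversible O-addition is drained by the irreversible C–C bond formation and lactol closure, and a threefold excess of the cheap triphenol should keep the more hindered product from reacting again. The silyl ether on O5 keeps the chain oxygen from closing onto the iminium ion by oxa-Michael addition.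

Step 7
Reactants: 9 (4R)-4-{(2S)-2-(tert-butyldimethylsilyloxy)-4-[4-(methoxymethoxy)phenyl]butyl}chromane-2,5,7-triol; 10 1-bromo-4-(methoxymethoxy)benzene
Product: 12 2-{(3S,5S)-5-(tert-butyldimethylsilyloxy)-1-hydroxy-1,7-bis[4-(methoxymethoxy)phenyl]heptan-3-yl}benzene-1,3,5-triol (C1 epimers), via 4-(methoxymethoxy)phenylmagnesium bromide 11 (not isolated)
Conditions: 10, Mg, THF, rt; then 9 added to 11 (6 equiv), THF, 0 °C → rt; aq NH4Cl
Reagents that add atoms: none
Why: After deprotonation the lactol opens to its phenoxide–aldehyde tautomer and Grignard addition forms the C6–aryl bond; the new carbinol centre is uncontrolled, which is harmless because it is ionised in step 12.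

Step 8
Reactants: 12 2-{(3S,5S)-5-(tert-butyldimethylsilyloxy)-1-hydroxy-1,7-bis[4-(methoxymethoxy)phenyl]heptan-3-yl}benzene-1,3,5-triol
Product: 13 2-{(3S,5S)-5-(tert-butyldimethylsilyloxy)-1-hydroxy-1,7-bis[4-(methoxymethoxy)phenyl]heptan-3-yl}-5-(triisopropylsilyloxy)benzene-1,3-diol
Conditions: TIPSCl (1.05 equiv), imidazole, DMF, 0 °C
Reagents that add atoms: triisopropylsilyl chloride, CC(C)[Si](Cl)(C(C)C)C(C)C
Why: Sterically governed silylation should pick the para hydroxyl, the only one flanked by two ring hydrogens, since each ortho hydroxyl sits next to the branched benzylic carbon and the secondary alcohol is inert to TIPSCl/imidazole at 0 °C.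

Step 9
Reactants: 13 2-{(3S,5S)-5-(tert-butyldimethylsilyloxy)-1-hydroxy-1,7-bis[4-(methoxymethoxy)phenyl]heptan-3-yl}-5-(triisopropylsilyloxy)benzene-1,3-diol
Product: 14 (3S,5S)-5-(tert-butyldimethylsilyloxy)-3-[2,6-bis(methoxymethoxy)-4-(triisopropylsilyloxy)phenyl]-1,7-bis[4-(methoxymethoxy)phenyl]heptan-1-ol
Conditions: MOMCl (3 equiv), K2CO3, acetone, rt → 40 °C
Reagents that add atoms: chloromethyl methyl ether, COCCl
Why: Carbonate deprotonates only the two phenols, whose O-alkylation by the small, hard chloro ether caps them as acetals while the benzylic alcohol and both silyl ethers remain.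

Step 10
Reactants: 14 (3S,5S)-5-(tert-butyldimethylsilyloxy)-3-[2,6-bis(methoxymethoxy)-4-(triisopropylsilyloxy)phenyl]-1,7-bis[4-(methoxymethoxy)phenyl]heptan-1-ol
Product: 15 (3R,5S)-3-[4-hydroxy-2,6-bis(methoxymethoxy)phenyl]-1,7-bis[4-(methoxymethoxy)phenyl]heptane-1,5-diol
Conditions: Bu4NF (3 equiv), THF, 0 °C → rt
Reagents that add atoms: none
Why: Fluoride-driven Si–O cleavage should remove the aryl triisopropylsilyl group quickly and the secondary tert-butyldimethylsilyl group more slowly, with the MOM acetals inert.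

Step 11
Reactants: 15 (3R,5S)-3-[4-hydroxy-2,6-bis(methoxymethoxy)phenyl]-1,7-bis[4-(methoxymethoxy)phenyl]heptane-1,5-diol
Product: 16 (3R,5S)-3-[4-methoxy-2,6-bis(methoxymethoxy)phenyl]-1,7-bis[4-(methoxymethoxy)phenyl]heptane-1,5-diol
Conditions: MeI, K2CO3, acetone, rt
Reagents that add atoms: iodomethane, CI
Why: Williamson methylation under carbonate touches only the single phenol, the two secondary alcohols being too weakly acidic to react.

Step 12
Reactants: 16 (3R,5S)-3-[4-methoxy-2,6-bis(methoxymethoxy)phenyl]-1,7-bis[4-(methoxymethoxy)phenyl]heptane-1,5-diol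
Product: 17 (2S,4R,6S)-4-[4-methoxy-2,6-bis(methoxymethoxy)phenyl]-2-{2-[4-(methoxymethoxy)phenyl]ethyl}-6-[4-(methoxymethoxy)phenyl]oxane
Conditions: camphorsulfonic acid (10 mol%), 4 Å MS, CH2Cl2, 0 °C → rt
Reagents that add atoms: none
Why: In this acid-catalysed dehydrative etherification the alkoxy-stabilised benzylic cation from either C1 epimer is trapped by the C5 hydroxyl to form the O1–C6 bond with C2 untouched, and reversible ionisation should funnel C6 to the all-equatorial 2,4,6-cis chair (6S) under catalytic acid too mild to cleave aryl MOM acetals.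

Step 13
Reactants: 17 (2S,4R,6S)-4-[4-methoxy-2,6-bis(methoxymethoxy)phenyl]-2-{2-[4-(methoxymethoxy)phenyl]ethyl}-6-[4-(methoxymethoxy)phenyl]oxane
Product: 19 1-[6-methoxy-2,4-bis(methoxymethoxy)-3-{(2S,4R,6S)-2-{2-[4-(methoxymethoxy)phenyl]ethyl}-6-[4-(methoxymethoxy)phenyl]oxan-4-yl}phenyl]ethan-1-one, via ring A aryllithium 18 (not isolated)
Conditions: n-BuLi (1.2 equiv), TMEDA, THF, −20 → 0 °C; then MeC(O)N(OMe)Me, −78 °C → rt
Reagents that add atoms: N-methoxy-N-methylacetamide, CON(C)C(C)=O
Why: Directed ortho-metalation should remove a ring A hydrogen flanked by OMe and OMOM (two equivalent, doubly activated sites), and acylation of the aryllithium by the Weinreb amide stops at the ketone because the chelated tetrahedral adduct survives until work-up.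

Step 14
Reactants: 19 1-[6-methoxy-2,4-bis(methoxymethoxy)-3-{(2S,4R,6S)-2-{2-[4-(methoxymethoxy)phenyl]ethyl}-6-[4-(methoxymethoxy)phenyl]oxan-4-yl}phenyl]ethan-1-one; 20 4-(methoxymethoxy)benzaldehyde
Product: 22 (2E)-1-[6-methoxy-2,4-bis(methoxymethoxy)-3-{(2S,4R,6S)-2-{2-[4-(methoxymethoxy)phenyl]ethyl}-6-[4-(methoxymethoxy)phenyl]oxan-4-yl}phenyl]-3-[4-(methoxymethoxy)phenyl]prop-2-en-1-one, via β-hydroxy ketone 21 (not isolated)
Conditions: KOH, EtOH/H2O, rt → 40 °C
Reagents that add atoms: none
Why: In the Claisen–Schmidt condensation the methyl ketone enolate adds to the non-enolisable aldehyde and E1cB dehydration of the aldol gives the conjugated E-enone, with no phenoxide present to deactivate either partner.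

Step 15
Reactants: 22 (2E)-1-[6-methoxy-2,4-bis(methoxymethoxy)-3-{(2S,4R,6S)-2-{2-[4-(methoxymethoxy)phenyl]ethyl}-6-[4-(methoxymethoxy)phenyl]oxan-4-yl}phenyl]-3-[4-(methoxymethoxy)phenyl]prop-2-en-1-one
Product: 23 (2E)-1-[2,4-dihydroxy-6-methoxy-3-{(2S,4R,6S)-2-[2-(4-hydroxyphenyl)ethyl]-6-(4-hydroxyphenyl)oxan-4-yl}phenyl]-3-(4-hydroxyphenyl)prop-2-en-1-one (CNP0215517.1)
Conditions: 3 M HCl, MeOH/THF, rt
Reagents that add atoms: none
Why: Acid-catalysed acetal solvolysis should strip all five MOM groups at room temperature while the enone, the methyl ether and the oxane survive, the oxane already being the thermodynamic all-equatorial isomer.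

**Compound list**
1 | methyl 3-(4-hydroxyphenyl)propanoate | COC(=O)CCc1ccc(O)cc1 | starting material
2 | methyl 3-[4-(methoxymethoxy)phenyl]propanoate | COCOc1ccc(CCC(=O)OC)cc1 | intermediate
3 | 3-[4-(methoxymethoxy)phenyl]propanal | COCOc1ccc(CCC=O)cc1 | intermediate
4 | (3S)-1-[4-(methoxymethoxy)phenyl]hex-5-en-3-ol | C=CC[C@@H](O)CCc1ccc(OCOC)cc1 | intermediate
5 | tert-butyl{[(3S)-1-[4-(methoxymethoxy)phenyl]hex-5-en-3-yl]oxy}dimethylsilane | C=CC[C@@H](O[Si](C)(C)C(C)(C)C)CCc1ccc(OCOC)cc1 | intermediate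
6 | (2E,5S)-5-(tert-butyldimethylsilyloxy)-7-[4-(methoxymethoxy)phenyl]hept-2-enal | O=C/C=C/C[C@@H](O[Si](C)(C)C(C)(C)C)CCc1ccc(OCOC)cc1 | intermediate
7 | phloroglucinol (benzene-1,3,5-triol) | Oc1cc(O)cc(O)c1 | starting material
8 | (3R,5S)-5-(tert-butyldimethylsilyloxy)-7-[4-(methoxymethoxy)phenyl]-3-(2,4,6-trihydroxyphenyl)heptanal | O=CC[C@@H](C[C@@H](O[Si](C)(C)C(C)(C)C)CCc1ccc(OCOC)cc1)c1c(O)cc(O)cc1O | intermediate
9 | (4R)-4-{(2S)-2-(tert-butyldimethylsilyloxy)-4-[4-(methoxymethoxy)phenyl]butyl}chromane-2,5,7-triol, both anomers | OC1C[C@@H](C[C@@H](O[Si](C)(C)C(C)(C)C)CCc2ccc(OCOC)cc2)c2c(O)cc(O)cc2O1 | intermediate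
10 | 1-bromo-4-(methoxymethoxy)benzene | COCOc1ccc(Br)cc1 | starting material
11 | 4-(methoxymethoxy)phenylmagnesium bromide | COCOc1ccc([Mg]Br)cc1 | intermediate
12 | 2-{(3S,5S)-5-(tert-butyldimethylsilyloxy)-1-hydroxy-1,7-bis[4-(methoxymethoxy)phenyl]heptan-3-yl}benzene-1,3,5-triol, C1 epimers | OC(C[C@@H](C[C@@H](O[Si](C)(C)C(C)(C)C)CCc1ccc(OCOC)cc1)c1c(O)cc(O)cc1O)c1ccc(OCOC)cc1 | intermediate
13 | 2-{(3S,5S)-5-(tert-butyldimethylsilyloxy)-1-hydroxy-1,7-bis[4-(methoxymethoxy)phenyl]heptan-3-yl}-5-(triisopropylsilyloxy)benzene-1,3-diol, C1 epimers | OC(C[C@@H](C[C@@H](O[Si](C)(C)C(C)(C)C)CCc1ccc(OCOC)cc1)c1c(O)cc(O[Si](C(C)C)(C(C)C)C(C)C)cc1O)c1ccc(OCOC)cc1 | intermediate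
14 | (3S,5S)-5-(tert-butyldimethylsilyloxy)-3-[2,6-bis(methoxymethoxy)-4-(triisopropylsilyloxy)phenyl]-1,7-bis[4-(methoxymethoxy)phenyl]heptan-1-ol, C1 epimers | OC(C[C@@H](C[C@@H](O[Si](C)(C)C(C)(C)C)CCc1ccc(OCOC)cc1)c1c(OCOC)cc(O[Si](C(C)C)(C(C)C)C(C)C)cc1OCOC)c1ccc(OCOC)cc1 | intermediate
15 | (3R,5S)-3-[4-hydroxy-2,6-bis(methoxymethoxy)phenyl]-1,7-bis[4-(methoxymethoxy)phenyl]heptane-1,5-diol, C1 epimers | OC(C[C@@H](C[C@@H](O)CCc1ccc(OCOC)cc1)c1c(OCOC)cc(O)cc1OCOC)c1ccc(OCOC)cc1 | intermediate
16 | (3R,5S)-3-[4-methoxy-2,6-bis(methoxymethoxy)phenyl]-1,7-bis[4-(methoxymethoxy)phenyl]heptane-1,5-diol, C1 epimers | OC(C[C@@H](C[C@@H](O)CCc1ccc(OCOC)cc1)c1c(OCOC)cc(OC)cc1OCOC)c1ccc(OCOC)cc1 | intermediate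
17 | (2S,4R,6S)-4-[4-methoxy-2,6-bis(methoxymethoxy)phenyl]-2-{2-[4-(methoxymethoxy)phenyl]ethyl}-6-[4-(methoxymethoxy)phenyl]oxane | COc1cc(OCOC)c([C@@H]2C[C@H](CCc3ccc(OCOC)cc3)O[C@H](c3ccc(OCOC)cc3)C2)c(OCOC)c1 | intermediate
18 | [6-methoxy-2,4-bis(methoxymethoxy)-3-{(2S,4R,6S)-2-{2-[4-(methoxymethoxy)phenyl]ethyl}-6-[4-(methoxymethoxy)phenyl]oxan-4-yl}phenyl]lithium | COc1cc(OCOC)c([C@@H]2C[C@H](CCc3ccc(OCOC)cc3)O[C@H](c3ccc(OCOC)cc3)C2)c(OCOC)c1[Li] | intermediate
19 | 1-[6-methoxy-2,4-bis(methoxymethoxy)-3-{(2S,4R,6S)-2-{2-[4-(methoxymethoxy)phenyl]ethyl}-6-[4-(methoxymethoxy)phenyl]oxan-4-yl}phenyl]ethan-1-one | COc1cc(OCOC)c([C@@H]2C[C@H](CCc3ccc(OCOC)cc3)O[C@H](c3ccc(OCOC)cc3)C2)c(OCOC)c1C(C)=O | intermediate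
20 | 4-(methoxymethoxy)benzaldehyde | COCOc1ccc(C=O)cc1 | starting material
21 | 3-hydroxy-1-[6-methoxy-2,4-bis(methoxymethoxy)-3-{(2S,4R,6S)-2-{2-[4-(methoxymethoxy)phenyl]ethyl}-6-[4-(methoxymethoxy)phenyl]oxan-4-yl}phenyl]-3-[4-(methoxymethoxy)phenyl]propan-1-one, carbinol epimers | COc1cc(OCOC)c([C@@H]2C[C@H](CCc3ccc(OCOC)cc3)O[C@H](c3ccc(OCOC)cc3)C2)c(OCOC)c1C(=O)CC(O)c1ccc(OCOC)cc1 | intermediate
22 | (2E)-1-[6-methoxy-2,4-bis(methoxymethoxy)-3-{(2S,4R,6S)-2-{2-[4-(methoxymethoxy)phenyl]ethyl}-6-[4-(methoxymethoxy)phenyl]oxan-4-yl}phenyl]-3-[4-(methoxymethoxy)phenyl]prop-2-en-1-one | COc1cc(OCOC)c([C@@H]2C[C@H](CCc3ccc(OCOC)cc3)O[C@H](c3ccc(OCOC)cc3)C2)c(OCOC)c1C(=O)/C=C/c1ccc(OCOC)cc1 | intermediate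
23 | (2E)-1-[2,4-dihydroxy-6-methoxy-3-{(2S,4R,6S)-2-[2-(4-hydroxyphenyl)ethyl]-6-(4-hydroxyphenyl)oxan-4-yl}phenyl]-3-(4-hydroxyphenyl)prop-2-en-1-one | COc1cc(O)c([C@@H]2C[C@H](CCc3ccc(O)cc3)O[C@H](c3ccc(O)cc3)C2)c(O)c1C(=O)/C=C/c1ccc(O)cc1 | target

**Step count**
Total: 15 steps. Longest linear sequence: 15 steps (1 → 23); 7, 10 and 20 enter as bought materials.

**Steps most likely to fail**

Step 6. The lactol product is still an electron-rich resorcinol and may be alkylated a second time, and the acidic, sparingly soluble triphenol may slow iminium turnover, costing rate and enantioselectivity in the polar medium it requires. The fallback sets out from 6 and masks two of the three hydroxyls before the C–C bond is made. Commercial 3,5-bis(benzyloxy)phenol, a 3,5-dialkoxyphenol soluble in toluene with a single kind of site next to its one free OH, would be added to 6 under the same amine catalyst to give the 5,7-bis(benzyloxy)chroman-2-ol F1. Hydrogenolysis (H2, Pd/C, EtOAc), which the MOM acetal, silyl ether and lactol should tolerate, comes back to the route at 9.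

Step 8. Site discrimination among the three phenols may be insufficient, with silylation at a flanking hydroxyl or twice. The fallback sets out from 9 and moves the differentiation to the lactol, where one flanking oxygen is locked in the pyran ring and only the peri-hindered 5-OH competes with 7-OH. TIPSCl/imidazole on 9 would give the 7-triisopropylsilyl ether F2, and addition of Grignard reagent 11 (4 equiv) to F2 comes back to the route at 13.

Step 13. Metalation may occur at the wrong position, next to a MOM ether on one of the two 4-(methoxymethoxy)phenyl rings or at the benzylic C6–H, and the hindered aryllithium may enolise the Weinreb amide instead of adding to it. The fallback sets out from 17 and fixes the site by electrophilic substitution instead of deprotonation. NBS (1.0 equiv, CH2Cl2, −20 °C) should brominate ring A, by far the most electron-rich arene and with two equivalent open positions, to the ring A monobromide F3. Bromine–lithium exchange with n-BuLi at −78 °C then gives aryllithium 18 regiospecifically, where the route is rejoined.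

**Further compounds**
F1 | step 6 | (4R)-5,7-bis(benzyloxy)-4-{(2S)-2-(tert-butyldimethylsilyloxy)-4-[4-(methoxymethoxy)phenyl]butyl}chroman-2-ol | OC1C[C@@H](C[C@@H](O[Si](C)(C)C(C)(C)C)CCc2ccc(OCOC)cc2)c2c(OCc3ccccc3)cc(OCc3ccccc3)cc2O1
F2 | step 8 | (4R)-4-{(2S)-2-(tert-butyldimethylsilyloxy)-4-[4-(methoxymethoxy)phenyl]butyl}-7-(triisopropylsilyloxy)chromane-2,5-diol | OC1C[C@@H](C[C@@H](O[Si](C)(C)C(C)(C)C)CCc2ccc(OCOC)cc2)c2c(O)cc(O[Si](C(C)C)(C(C)C)C(C)C)cc2O1
F3 | step 13 | (2S,4R,6S)-4-[3-bromo-4-methoxy-2,6-bis(methoxymethoxy)phenyl]-2-{2-[4-(methoxymethoxy)phenyl]ethyl}-6-[4-(methoxymethoxy)phenyl]oxane | COc1cc(OCOC)c([C@@H]2C[C@H](CCc3ccc(OCOC)cc3)O[C@H](c3ccc(OCOC)cc3)C2)c(OCOC)c1Br
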